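**Retrosynthetic overview**
1. Target 12 ⇐ (R)-acetate 11 ⇐ racemic lactol 10. The lactol epimerises through the open aldehyde-acid, so a lipase can funnel it into one acetate (dynamic kinetic resolution); acyl-side deacetylation then frees 12.
2. Lactol ring (formed last): 10 ⇐ formylated acetal ester 9. Unmasking the aldehyde next to the carboxyl closes the hydroxyphthalide spontaneously, as the polyketide aldehyde-acid does in nature.
3. 9 ⇐ 8 by ortho-formylation of the one free ring carbon; 8 ⇐ resorcylate 4 + dienone 7 by C-alkylation between the two phenols.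
4. Benzene ring (formed first): 4 ⇐ linear tetraketide 3 by C-2→C-7 aldol condensation/aromatisation (orsellinic acid folding); 3 ⇐ 1 + 2 by Claisen chain extension.
5. 7 ⇐ (E)-dodec-2-enal 5 + vinyl Grignard, then oxidation.

Assumption: the lactol carbon is a hemiacylal that can epimerise via the open aldehyde-acid, so (R) is fixed late as the stable acetate 11 and free 12 is released last and kept cold, neutral and dry; 8–12 are drawn as open keto-phenols although they can close reversibly to 2-chromanol hemiketals.

**Route**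

Step 1
Reactants: 1 methyl 3,5-dioxohexanoate; 2 methyl 2,2-dimethoxyacetate
Product: 4 methyl 2-(dimethoxymethyl)-4,6-dihydroxybenzoate, via linear tetraketide 3 (not isolated)
Conditions: 1 (2 equiv), LDA (6.2 equiv), THF, 0 °C; 2 (1 equiv), −78 → 0 °C; AcOH; then Ca(OAc)2, MeOH, rt
Reagents that add atoms: none
Why: Claisen acylation of the terminal carbanion of the trianion of 1 (Harris-type polyketide chain extension) gives tetraketide 3, whose C-2 methylene attacks the alkoxy-activated C-7 ketone in an intramolecular aldol condensation and aromatises by dehydration/enolisation under the mild calcium conditions that favour this folding over Claisen cyclisation; no stereocentre is formed.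

Step 2
Reactants: 5 (2E)-dodec-2-enal
Product: 6 (4E)-tetradeca-1,4-dien-3-ol (racemic)
Conditions: CH2=CHMgBr (1.2 equiv), THF, −78 → 0 °C; aq. NH4Cl
Reagents that add atoms: vinylmagnesium bromide, C=C[Mg]Br
Why: Grignard 1,2-addition to the enal is fast and leaves the E-alkene untouched; the new carbinol centre is racemic and is removed in step 3.

Step 3
Reactants: 6 (4E)-tetradeca-1,4-dien-3-ol
Product: 7 (4E)-tetradeca-1,4-dien-3-one
Conditions: activated MnO2, CH2Cl2, rt (product stored cold with BHT)
Reagents that add atoms: none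
Why: MnO2 allylic oxidation is selective for the bis-allylic alcohol and does not touch or isomerise either alkene.

Step 4
Reactants: 4 methyl 2-(dimethoxymethyl)-4,6-dihydroxybenzoate; 7 (4E)-tetradeca-1,4-dien-3-one
Product: 8 methyl 6-(dimethoxymethyl)-2,4-dihydroxy-3-[(4E)-3-oxotetradec-4-en-1-yl]benzoate
Conditions: ethylenediammonium diacetate (20 mol %), MeOH, 50 °C, slow addition of 7 (1.1 equiv)
Reagents that add atoms: none
Why: Friedel–Crafts-type Michael addition of the ring carbon flanked by both hydroxyls (the site that 2,4-dihydroxyaryl carbonyl compounds use in Mannich reactions and amine-mediated chromene annulations) to the unhindered vinyl terminus of the dienone, activated as its iminium ion; the other free ring carbon is shielded by the acetal, the substituted enone terminus is much less electrophilic, and MeOH keeps the dimethyl acetal intact.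

Step 5
Reactants: 8 methyl 6-(dimethoxymethyl)-2,4-dihydroxy-3-[(4E)-3-oxotetradec-4-en-1-yl]benzoate
Product: 10 rac-3,5,7-trihydroxy-1-oxo-6-[(4E)-3-oxotetradec-4-en-1-yl]-1,3-dihydro-2-benzofuran-4-carbaldehyde, via formylated acetal ester 9 (not isolated)
Conditions: MgCl2, Et3N, (CH2O)n, THF, 65 °C; aqueous work-up; then 2 M HCl, THF, 45 °C
Reagents that add atoms: paraformaldehyde (formaldehyde unit), C=O; water, O
Why: Magnesium phenoxide-directed ortho-formylation (Casiraghi–Skattebøl) can only occur at the single free ring position, and acid then hydrolyses the acetal so that the liberated aldehyde, as its hydrate, attacks the neighbouring ester and closes the hydroxyphthalide by ring–chain tautomerism as in the biosynthesis; the lactol centre is formed racemic here.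

Step 6
Reactants: 10 rac-3,5,7-trihydroxy-1-oxo-6-[(4E)-3-oxotetradec-4-en-1-yl]-1,3-dihydro-2-benzofuran-4-carbaldehyde
Product: 11 (1R)-7-formyl-4,6-dihydroxy-3-oxo-5-[(4E)-3-oxotetradec-4-en-1-yl]-1,3-dihydro-2-benzofuran-1-yl acetate
Conditions: Burkholderia cepacia lipase (Amano PS-IM), vinyl acetate (5 equiv), toluene, 40 °C
Reagents that add atoms: vinyl acetate, C=COC(C)=O
Why: Lipase-catalysed dynamic kinetic resolution (enantioselective transesterification, as known for γ-hydroxybutenolide lactols): the lactol enantiomers interconvert through the open 2-formylbenzoic acid while the enzyme, chosen in a short screen for the (R)-acetate, acetylates only the (R)-lactol, so the ring closure is drawn to one configuration; the chelated, hindered phenols are not acylated.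

Step 7
Reactants: 11 (1R)-7-formyl-4,6-dihydroxy-3-oxo-5-[(4E)-3-oxotetradec-4-en-1-yl]-1,3-dihydro-2-benzofuran-1-yl acetate
Product: 12 (3R)-3,5,7-trihydroxy-1-oxo-6-[(4E)-3-oxotetradec-4-en-1-yl]-1,3-dihydro-2-benzofuran-4-carbaldehyde
Conditions: same lipase, n-BuOH (3 equiv), dry MTBE, 4 °C; filter, evaporate below 10 °C
Reagents that add atoms: none
Why: Lipase-catalysed alcoholysis (transesterification to butanol) cleaves only the acyl–oxygen bond, so the C-3–O bond and the (R) configuration are untouched, and the neutral, cold, amine-free medium suppresses ring–chain epimerisation.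

**Compound list**
1 | methyl 3,5-dioxohexanoate | COC(=O)CC(=O)CC(C)=O | starting material
2 | methyl 2,2-dimethoxyacetate | COC(OC)C(=O)OC | starting material
3 | methyl 8,8-dimethoxy-3,5,7-trioxooctanoate (linear tetraketide) | COC(=O)CC(=O)CC(=O)CC(=O)C(OC)OC | intermediate
4 | methyl 2-(dimethoxymethyl)-4,6-dihydroxybenzoate | COC(=O)c1c(O)cc(O)cc1C(OC)OC | intermediate
5 | (2E)-dodec-2-enal | CCCCCCCCC/C=C/C=O | starting material
6 | (4E)-tetradeca-1,4-dien-3-ol (racemic) | CCCCCCCCC/C=C/C(O)C=C | intermediate
7 | (4E)-tetradeca-1,4-dien-3-one | CCCCCCCCC/C=C/C(=O)C=C | intermediate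
8 | methyl 6-(dimethoxymethyl)-2,4-dihydroxy-3-[(4E)-3-oxotetradec-4-en-1-yl]benzoate | CCCCCCCCC/C=C/C(=O)CCc1c(O)cc(C(OC)OC)c(C(=O)OC)c1O | intermediate
9 | methyl 2-(dimethoxymethyl)-3-formyl-4,6-dihydroxy-5-[(4E)-3-oxotetradec-4-en-1-yl]benzoate | CCCCCCCCC/C=C/C(=O)CCc1c(O)c(C=O)c(C(OC)OC)c(C(=O)OC)c1O | intermediate
10 | rac-3,5,7-trihydroxy-1-oxo-6-[(4E)-3-oxotetradec-4-en-1-yl]-1,3-dihydro-2-benzofuran-4-carbaldehyde | CCCCCCCCC/C=C/C(=O)CCc1c(O)c(C=O)c2c(c1O)C(=O)OC2O | intermediate
11 | (1R)-7-formyl-4,6-dihydroxy-3-oxo-5-[(4E)-3-oxotetradec-4-en-1-yl]-1,3-dihydro-2-benzofuran-1-yl acetate | CCCCCCCCC/C=C/C(=O)CCc1c(O)c(C=O)c2c(c1O)C(=O)O[C@H]2OC(C)=O | intermediate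
12 | (3R)-3,5,7-trihydroxy-1-oxo-6-[(4E)-3-oxotetradec-4-en-1-yl]-1,3-dihydro-2-benzofuran-4-carbaldehyde | CCCCCCCCC/C=C/C(=O)CCc1c(O)c(C=O)c2c(c1O)C(=O)O[C@H]2O | target

**Count and risks**
Total steps: 7. Longest linear sequence: 6 (steps 2–7, from 5).

Most likely to fail, first: step 4, where C-alkylation may be slow, go to oxygen, or hit the other ring carbon. The fallback sets out from 4 and comes back at 8.
- Mannich aminomethylation of 4 (aq. CH2O, Me2NH, EtOH) at the carbon between the phenols gives methyl 6-(dimethoxymethyl)-3-[(dimethylamino)methyl]-2,4-dihydroxybenzoate F1.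
- Separately, Wittig olefination of decanal with (acetylmethylene)triphenylphosphorane gives (3E)-tridec-3-en-2-one F2, which is silylated (TMSOTf, Et3N) to (3E)-2-(trimethylsilyloxy)trideca-1,3-diene F3.
- Heating F1 with F3 (toluene, 110 °C) expels dimethylamine to form the ortho-quinone methide, which is trapped by inverse-demand hetero-Diels–Alder reaction as methyl 7-(dimethoxymethyl)-5-hydroxy-2-[(trimethylsilyl)oxy]-2-[(1E)-undec-1-en-1-yl]-3,4-dihydro-2H-chromene-6-carboxylate F4 (or its regioisomer closed through the other phenol).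
- Mild hydrolysis (aq. citric acid, THF) opens F4 to 8.

Second: step 5, where the enone and its α-methylene may not survive Mg/Et3N/formaldehyde at 65 °C. The fallback sets out from 8 and comes back at 9, which then takes the acid treatment of step 5.
- NBS (MeCN, 0 °C) brominates the only free ring position to give methyl 3-bromo-2-(dimethoxymethyl)-4,6-dihydroxy-5-[(4E)-3-oxotetradec-4-en-1-yl]benzoate F5.
- Suzuki–Miyaura vinylation (potassium vinyltrifluoroborate, PdCl2(dppf), K2CO3, THF/H2O) gives methyl 2-(dimethoxymethyl)-3-ethenyl-4,6-dihydroxy-5-[(4E)-3-oxotetradec-4-en-1-yl]benzoate F6.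
- Lemieux–Johnson cleavage (cat. OsO4, NaIO4, 2,6-lutidine) attacks the electron-rich styrene much faster than the enone and gives 9.

Third: step 6, where the lipase may show low selectivity or the wrong sense on this crowded lactol; step 7 could also erode ee. The fallback sets out from 10 and comes back at 12, bypassing steps 6 and 7: 10 is resolved directly by preparative chiral SFC at 5 °C (cellulose carbamate phase, CO2/iPrOH), and the (S) fraction is re-equilibrated to racemic 10 (wet THF, trace AcOH) and recycled. This fallback makes no new compound (F0).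

**Further compounds**
F1 | step 4 | methyl 6-(dimethoxymethyl)-3-[(dimethylamino)methyl]-2,4-dihydroxybenzoate | COC(=O)c1c(O)c(CN(C)C)c(O)cc1C(OC)OC
F2 | step 4 | (3E)-tridec-3-en-2-one | CCCCCCCCC/C=C/C(C)=O
F3 | step 4 | (3E)-2-(trimethylsilyloxy)trideca-1,3-diene | CCCCCCCCC/C=C/C(=C)O[Si](C)(C)C
F4 | step 4 | methyl 7-(dimethoxymethyl)-5-hydroxy-2-[(trimethylsilyl)oxy]-2-[(1E)-undec-1-en-1-yl]-3,4-dihydro-2H-chromene-6-carboxylate | COC(=O)c1c(O)c2c(cc1C(OC)OC)OC(O[Si](C)(C)C)(/C=C/CCCCCCCCC)CC2
F5 | step 5 | methyl 3-bromo-2-(dimethoxymethyl)-4,6-dihydroxy-5-[(4E)-3-oxotetradec-4-en-1-yl]benzoate | CCCCCCCCC/C=C/C(=O)CCc1c(O)c(Br)c(C(OC)OC)c(C(=O)OC)c1O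
F6 | step 5 | methyl 2-(dimethoxymethyl)-3-ethenyl-4,6-dihydroxy-5-[(4E)-3-oxotetradec-4-en-1-yl]benzoate | CCCCCCCCC/C=C/C(=O)CCc1c(O)c(C=C)c(C(OC)OC)c(C(=O)OC)c1O
F0 | step 6 | none | none
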